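A small charge of Z ended with a smaller share as Q than a large one: Thursday's run at 0.15 M stood at 35.2% after 60.0 min, and Friday's at 0.60 M stood at 89.5% after 25.0 min.

| flask | Z | X | temperature | remark | time |
|---|---|---|---|---|---|
| Thursday's | 0.15 M | 4 equiv | 30 °C | run made earlier |  |
| Friday's | 0.60 M | 4 equiv | 41 °C | run made earlier |  |
| summer | 0.30 M | 4.00 equiv | 25 °C |  | 1.0 h |
| noon | 0.30 M | 4.00 equiv | 35 °C |  | 1.0 h |
| autumn | 0.30 M | 4.00 equiv | 45 °C |  | 1.0 h |

| run | time / min | Q / % | Z / % |
|---|---|---|---|
| Thursday's | 10.0 | 50.2 | 28.0 |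
| Thursday's | 20.0 | 47.4 | 26.0 |
| Thursday's | 30.0 | 45.0 | 25.6 |
| Thursday's | 40.0 | 39.0 | 26.1 |
| Thursday's | 50.0 | 38.0 | 26.3 |
| Thursday's | 60.0 | 35.2 | 26.6 |
| Friday's | 5.00 | 82.9 | 1.7 |
| Friday's | 10.0 | 84.2 | 1.6 |
| Friday's | 15.0 | 87.2 | 0.9 |
| Friday's | 20.0 | 88.4 | 1.2 |
| Friday's | 25.0 | 89.5 | 0.7 |

(standard deviation of a reading: 0.5 percentage points)

- the numbers in the tables scatter with a standard deviation of 0.5 percentage points
- a reading or a percentage of Q counts all its forms, free or not

- which of the two there is more of at the end, summer (E / Q)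
- which of the two there is more of at the end, noon (E / Q)
- which of the two there is more of at the end, autumn (E / Q)
- final Q, as a percentage of the Z charged, in summer
- final Q, as a percentage of the Z charged, in noon
- final Q, as a percentage of the Z charged, in autumn

Minutes of the meeting held before the three flasks were run. The forecaster opened by expecting “higher concentration and higher temperature both to favour Q”. The forecast put Q ahead in summer, Q at noon and Q in autumn, with final Q at 45%, 64% and 83%.

I, taking the minutes, argued for reckoning with what is missing and not with what is made. Thursday's run, I said, lacks 0.0972 M: that is its shortfall, the concentration of charged Z not found as Q in any form at the last reading. Friday's run lacks 0.0630 M at its last reading. In percent the two shortfalls differ by a factor of 6.17, but in concentration by 1.54, although the charges differ by 4.00.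

The two runs differ in both charge and temperature, so I took it as an assumption, and not as a finding, that the shortfall follows the temperature and not the charge, as it might if part of Q stood out of solution. A colleague objected that Thursday's Q was still falling, from 50.2% to 35.2%, so this shortfall is a reading on the way. The objection was noted.

Drawing the logarithm of the shortfall as a straight line in temperature, I reckoned 0.118 M at 25 °C, 0.0798 M at 35 °C and 0.0538 M at 45 °C. Taking each as a fraction of the 0.30 M charge and subtracting it from one gives Q of 60.5%, 73.4% and 82.1%. My summer figure stands above the forecast's, and both were minuted.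

The flasks gave Q at 66.2%, 75.6% and 84.1%, with E at 25.2%, 18.1% and 11.3%.

2 Z → L (k = 1.10 × 10⁻⁵ M⁻¹ s⁻¹, Ea = 72.0 kJ mol⁻¹); X ⇌ J (K = 0.0790, k = 0.00330 s⁻¹, Ea = 86.0 kJ mol⁻¹, ΔH = −25.0 kJ mol⁻¹); Z + X ⇌ Q (K = 1.10 M⁻¹, k = 0.00510 M⁻¹ s⁻¹, Ea = 57.0 kJ mol⁻¹, ΔH = 26.0 kJ mol⁻¹); G ⇌ Q, rate k4*(cs4 - [Q]) while solid is left; crystals form when [Q] > cs4 (solubility = 25.0 mM, k = 0.500 s⁻¹); Z + X ⇌ E (K = 4.00 M⁻¹, k = 0.00120 M⁻¹ s⁻¹, Ea = 52.0 kJ mol⁻¹, ΔH = −13.0 kJ mol⁻¹); (constants at 25 °C) Summer stands 21 percentage points above the forecast, and its Q includes crystals G at 57.9%. The shortfalls came to 0.101 M, 0.0732 M and 0.0477 M, against the 0.118 M, 0.0798 M and 0.0538 M reckoned. Summer repeated with 0.075 M of Z charges less than the 0.118 M reckoned as summer's shortfall, so the reckoning gives that flask no Q; it ends with G at 0%, Z at 49.1% and Q at 13.3%.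

The data are calculated with made-up constants.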